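**Plan**
- Retrosynthesis first cuts the C6–C1'' bond that holds the geranyl chain on ring A. It then cuts O1–C8a and C4–C4a of ring C in a single operation.
- The double cut leaves 5-methoxy-3-(methoxymethoxy)benzyne (stored as an ortho-silyl aryl triflate) and an (S)-3-aryl-3-silyloxy N-methoxy-N-methylpropanamide that already carries ring B, C2 and C3.
- Enabling feature: ring A bears O1 on C8a and the acyl carbon C4 on the adjacent C4a, which lies next to the C5 oxygen. This is the 1,2-oxygen/carbon pattern a 3-alkoxyaryne leaves after taking up an oxygen nucleophile and then a carbon electrophile.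
- Forward: ring A is armed (steps 1–4), the chiral chain is made (steps 5–7), ring C closes in the aryne annulation (step 8), and MOM removal, C6 iodination and Stille geranylation follow (steps 9–12).
- Stereochemistry: the only stereocentre, C2 (S), comes from BINAP–ruthenium hydrogenation of the β-keto ester. Its C–O bond is never broken afterwards and all later steps avoid free base.

Key step: step 8

Remark: flavanone numbering is used (O1, C2, C3, C4, C4a, C5–C8, C8a; primes for ring B, double primes for the geranyl chain). The target is read as the 2S compound with 5-OH, 6-geranyl and 7-OMe.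

**Step 1**
Reactants: 1 5-methoxyresorcinol
Product: 2 3-methoxy-5-(methoxymethoxy)phenol
Conditions: MOMCl (1.0 equiv), i-Pr2NEt, CH2Cl2, 0 °C → rt
Reagents that add atoms: chloromethyl methyl ether, COCCl
Why: Williamson-type etherification (MOM protection) of one of two equivalent phenols with one equivalent of MOMCl; the mono-ether should be separable from bis-ether and unreacted 1, which can be recycled.

**Step 2**
Reactants: 2 3-methoxy-5-(methoxymethoxy)phenol
Product: 3 3-methoxy-5-(methoxymethoxy)phenyl isopropylcarbamate
Conditions: i-PrNCO, Et3N (cat.), CH2Cl2, rt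
Reagents that add atoms: isopropyl isocyanate, CC(C)N=C=O
Why: Amine-catalysed addition of the phenol to the isocyanate (carbamoylation) installs an N–H carbamate, a strong ortho-directing group that can later be removed under mild E1cB conditions.

**Step 3**
Reactants: 3 3-methoxy-5-(methoxymethoxy)phenyl isopropylcarbamate
Product: 7 5-methoxy-3-(methoxymethoxy)-2-(trimethylsilyl)phenyl isopropylcarbamate, via N-silyl carbamate 4 (not isolated), via aryllithium 5 (not isolated), via N-silyl arylsilane 6 (not isolated)
Conditions: TBSOTf, TMEDA, Et2O, 0 °C → rt; n-BuLi, TMEDA, −78 °C; TMSCl, −78 °C → rt; aq. NaHSO4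
Reagents that add atoms: chlorotrimethylsilane, C[Si](C)(C)Cl
Why: Directed ortho-metalation: the carbamate (silylated on nitrogen in the flask so that it tolerates n-BuLi) and the chelating OMOM group jointly acidify and coordinate at C2, so lithiation and C-silylation should occur there and not at C6 (carbamate/OMe) or C4 (OMOM/OMe), and the N–Si bond is hydrolysed on work-up.

**Step 4**
Reactants: 7 5-methoxy-3-(methoxymethoxy)-2-(trimethylsilyl)phenyl isopropylcarbamate
Product: 9 5-methoxy-3-(methoxymethoxy)-2-(trimethylsilyl)phenyl trifluoromethanesulfonate, via silylphenol 8 (not isolated)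
Conditions: DBU, Et2NH, MeCN, 40 °C; then PhNTf2, rt
Reagents that add atoms: N-phenylbis(trifluoromethanesulfonimide), O=S(=O)(N(c1ccccc1)S(=O)(=O)C(F)(F)F)C(F)(F)F
Why: DBU removes the N–H proton and the carbamate fragments (E1cB) to phenoxide 8 and isopropyl isocyanate, which Et2NH traps as a urea, and the phenoxide is then O-triflated by PhNTf2 in the same flask under conditions that leave the aryl–silicon bond and the MOM acetal untouched.

**Step 5**
Reactants: 10 methyl 3-(3,4-dimethoxyphenyl)-3-oxopropanoate
Product: 11 methyl (S)-3-(3,4-dimethoxyphenyl)-3-hydroxypropanoate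
Conditions: H2 (50 atm), RuCl2[(R)-BINAP] (cat.), MeOH, 50 °C
Reagents that add atoms: none
Why: Noyori asymmetric hydrogenation of a β-keto ester: the substrate chelates the BINAP–ruthenium hydride through both carbonyls, and (R)-BINAP should deliver hydride to the face that gives the S carbinol, as with benzoylacetates (S because aryl outranks CH2CO2Me).

**Step 6**
Reactants: 11 methyl (S)-3-(3,4-dimethoxyphenyl)-3-hydroxypropanoate
Product: 12 (S)-3-(3,4-dimethoxyphenyl)-3-hydroxy-N-methoxy-N-methylpropanamide
Conditions: MeNH(OMe)·HCl, i-PrMgCl, THF, −20 → 0 °C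
Reagents that add atoms: N,O-dimethylhydroxylamine hydrochloride, CNOC.Cl
Why: Ester aminolysis by the chloromagnesium amide of N,O-dimethylhydroxylamine (made in the flask with i-PrMgCl) gives the N-methoxy-N-methylamide directly from the unprotected hydroxy ester, whose carbinol is masked as the magnesium alkoxide and keeps its configuration.

**Step 7**
Reactants: 12 (S)-3-(3,4-dimethoxyphenyl)-3-hydroxy-N-methoxy-N-methylpropanamide
Product: 13 (S)-3-(3,4-dimethoxyphenyl)-N-methoxy-N-methyl-3-(trimethylsilyloxy)propanamide
Conditions: TMSCl, imidazole, CH2Cl2, 0 °C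
Reagents that add atoms: chlorotrimethylsilane, C[Si](C)(C)Cl
Why: Standard O-silylation of a secondary alcohol; the trimethylsilyl ether removes the only O–H proton from the annulation partner and is the group that fluoride will cleave to release the alkoxide in step 8.

**Step 8**
Reactants: 9 5-methoxy-3-(methoxymethoxy)-2-(trimethylsilyl)phenyl trifluoromethanesulfonate; 13 (S)-3-(3,4-dimethoxyphenyl)-N-methoxy-N-methyl-3-(trimethylsilyloxy)propanamide
Product: 16 (2S)-2-(3,4-dimethoxyphenyl)-7-methoxy-5-(methoxymethoxy)chroman-4-one, via aryne 14 (not isolated), via cesium carbinolamine alkoxide 15 (not isolated)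
Conditions: CsF (3 equiv), 18-crown-6, THF, rt, slow addition of 9 (1.3 equiv); then AcOH, 0 °C
Reagents that add atoms: none
Why: Proposed new method: fluoride attacks both silicon atoms, so the aryl silane expels triflate to give aryne 14 while the silyl ether gives the cesium alkoxide of 12 in a medium without any O–H proton; the alkoxide adds to the aryne carbon remote from the OMOM group (future C8a), the site opened by the distortion a 3-alkoxy substituent imposes, and leaves the aryl anion on C4a, where the adjacent C5 oxygen stabilises it inductively. That anion adds to the tethered N-methoxy-N-methylamide carbonyl in a 6-exo-trig closure that forms C4–C4a and ring C, and the carbinolamine alkoxide 15 should persist (poor leaving group, cesium held between O and OMe) until acetic acid releases the ketone, so the enolisable flavanone never meets a strong base. The closest known reaction type is the fluoride-induced annulation of arynes with salicylate esters to xanthones (O-arylation followed by acylation by the aryl anion), together with its nitrogen counterparts. No stereocentre is created: the carbinol C–O bond of 13 is never broken, so its S configuration becomes C2. The step needs regioselective addition (O at C8a, C at C4a), secured by the C5 OMOM group beside the triple bond, and acylation faster than protonation of the aryl anion, secured by the silyl ether, the aprotic solvent and the six-membered transition state.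

**Step 9**
Reactants: 16 (2S)-2-(3,4-dimethoxyphenyl)-7-methoxy-5-(methoxymethoxy)chroman-4-one
Product: 17 (2S)-2-(3,4-dimethoxyphenyl)-5-hydroxy-7-methoxychroman-4-one
Conditions: HCl (3 M aq., cat.), MeOH, 50 °C
Reagents that add atoms: none
Why: Acid-catalysed acetal exchange with methanol removes the MOM group, which lies peri to the carbonyl and is cleaved easily, while the acidic, base-free medium offers no pathway for retro-oxa-Michael opening of ring C, so C2 should stay S.

**Step 10**
Reactants: 17 (2S)-2-(3,4-dimethoxyphenyl)-5-hydroxy-7-methoxychroman-4-one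
Product: 18 (2S)-2-(3,4-dimethoxyphenyl)-5-hydroxy-6-iodo-7-methoxychroman-4-one
Conditions: BnMe3N·ICl2 (1.0 equiv), CaCO3, CH2Cl2/MeOH, rt
Reagents that add atoms: benzyltrimethylammonium dichloroiodate, C[N+](C)(C)Cc1ccccc1.Cl[I-]Cl
Why: Electrophilic aromatic iodination with a mild ICl2− source should go ortho to the free, chelated 5-hydroxyl (C6), the selectivity pattern known for 5-hydroxy-7-alkoxyflavonoids, ring A being far more activated than the dimethoxyphenyl ring; CaCO3 only scavenges HCl.

**Step 11**
Reactants: 19 geranyl bromide
Product: 20 tributyl[(2E)-3,7-dimethylocta-2,6-dien-1-yl]stannane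
Conditions: Bu3SnH, LiN(i-Pr)2, THF, 0 °C; then 19, −78 °C
Reagents that add atoms: tributyltin hydride, CCCC[SnH](CCCC)CCCC
Why: SN2 displacement of the primary allylic bromide by Bu3SnLi at low temperature should give the primary E-allylstannane without allylic transposition.

**Step 12**
Reactants: 18 (2S)-2-(3,4-dimethoxyphenyl)-5-hydroxy-6-iodo-7-methoxychroman-4-one; 20 tributyl[(2E)-3,7-dimethylocta-2,6-dien-1-yl]stannane
Product: 21 (2S)-2-(3,4-dimethoxyphenyl)-6-[(2E)-3,7-dimethylocta-2,6-dien-1-yl]-5-hydroxy-7-methoxychroman-4-one
Conditions: Pd(PPh3)4 (cat.), DMF, 80 °C, degassed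
Reagents that add atoms: none
Why: Stille cross-coupling of an aryl iodide with an allylstannane: oxidative addition, allyl transfer and reductive elimination at the less substituted allyl terminus should give the linear E-geranyl arene, and the neutral, base-free medium protects the C2 stereocentre of the 5-hydroxyflavanone.

**Compound list**
1 | 5-methoxyresorcinol | COc1cc(O)cc(O)c1 | starting material
2 | 3-methoxy-5-(methoxymethoxy)phenol | COCOc1cc(O)cc(OC)c1 | intermediate
3 | 3-methoxy-5-(methoxymethoxy)phenyl isopropylcarbamate | CC(C)NC(=O)Oc1cc(OC)cc(OCOC)c1 | intermediate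
4 | 3-methoxy-5-(methoxymethoxy)phenyl N-(tert-butyldimethylsilyl)-N-isopropylcarbamate (not isolated) | CC(C)N(C(=O)Oc1cc(OC)cc(OCOC)c1)[Si](C)(C)C(C)(C)C | intermediate
5 | 2-lithio derivative of 4, lithium between the carbamate and OMOM groups (not isolated) | CC(C)N(C(=O)Oc1cc(OC)cc(OCOC)c1[Li])[Si](C)(C)C(C)(C)C | intermediate
6 | 5-methoxy-3-(methoxymethoxy)-2-(trimethylsilyl)phenyl N-(tert-butyldimethylsilyl)-N-isopropylcarbamate (not isolated) | CC(C)N(C(=O)Oc1cc(OC)cc(OCOC)c1[Si](C)(C)C)[Si](C)(C)C(C)(C)C | intermediate
7 | 5-methoxy-3-(methoxymethoxy)-2-(trimethylsilyl)phenyl isopropylcarbamate | CC(C)NC(=O)Oc1cc(OC)cc(OCOC)c1[Si](C)(C)C | intermediate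
8 | 5-methoxy-3-(methoxymethoxy)-2-(trimethylsilyl)phenol (not isolated) | COCOc1cc(OC)cc(O)c1[Si](C)(C)C | intermediate
9 | 5-methoxy-3-(methoxymethoxy)-2-(trimethylsilyl)phenyl trifluoromethanesulfonate | C[Si](C)(C)c1c(OS(=O)(=O)C(F)(F)F)cc(OC)cc1OCOC | intermediate
10 | methyl 3-(3,4-dimethoxyphenyl)-3-oxopropanoate | COC(=O)CC(=O)c1ccc(OC)c(OC)c1 | starting material
11 | methyl (S)-3-(3,4-dimethoxyphenyl)-3-hydroxypropanoate | COc1ccc([C@@H](O)CC(=O)OC)cc1OC | intermediate
12 | (S)-3-(3,4-dimethoxyphenyl)-3-hydroxy-N-methoxy-N-methylpropanamide | COc1ccc([C@@H](O)CC(=O)N(C)OC)cc1OC | intermediate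
13 | (S)-3-(3,4-dimethoxyphenyl)-N-methoxy-N-methyl-3-(trimethylsilyloxy)propanamide | COc1ccc([C@@H](O[Si](C)(C)C)CC(=O)N(C)OC)cc1OC | intermediate
14 | 5-methoxy-3-(methoxymethoxy)benzyne (not isolated) | COCOC1=CC(OC)=CC#C1 | intermediate
15 | cesium (2S)-2-(3,4-dimethoxyphenyl)-7-methoxy-4-[methoxy(methyl)amino]-5-(methoxymethoxy)chroman-4-olate, C4 epimers (not isolated) | COc1ccc([C@@H]2CC([O-])(N(C)OC)c3c(cc(OC)cc3OCOC)O2)cc1OC.[Cs+] | intermediate
16 | (2S)-2-(3,4-dimethoxyphenyl)-7-methoxy-5-(methoxymethoxy)chroman-4-one | COc1ccc([C@@H]2CC(=O)c3c(cc(OC)cc3OCOC)O2)cc1OC | intermediate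
17 | (2S)-2-(3,4-dimethoxyphenyl)-5-hydroxy-7-methoxychroman-4-one | COc1ccc([C@@H]2CC(=O)c3c(cc(OC)cc3O)O2)cc1OC | intermediate
18 | (2S)-2-(3,4-dimethoxyphenyl)-5-hydroxy-6-iodo-7-methoxychroman-4-one | COc1ccc([C@@H]2CC(=O)c3c(cc(OC)c(I)c3O)O2)cc1OC | intermediate
19 | geranyl bromide, (2E)-1-bromo-3,7-dimethylocta-2,6-diene | CC(C)=CCC/C(C)=C/CBr | starting material
20 | tributyl[(2E)-3,7-dimethylocta-2,6-dien-1-yl]stannane | CC(C)=CCC/C(C)=C/C[Sn](CCCC)(CCCC)CCCC | intermediate
21 | (2S)-2-(3,4-dimethoxyphenyl)-6-[(2E)-3,7-dimethylocta-2,6-dien-1-yl]-5-hydroxy-7-methoxychroman-4-one (CNP0310479.1) | COc1ccc([C@@H]2CC(=O)c3c(cc(OC)c(C/C=C(\C)CCC=C(C)C)c3O)O2)cc1OC | target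

**Step count and risks**
Total step count: 12.
Longest linear sequence: 8 steps (steps 1, 2, 3, 4, 8, 9, 10, 12, from 5-methoxyresorcinol).

Steps most likely to fail:

1. Step 8 (proposed method). The aryl anion may be protonated before it acylates, which would stop at simple O-arylation. The carbinolamine may also collapse in the flask, so that the liberated amide base opens ring C through the enolate and erodes C2, or the free alkoxide may undergo retro-aldol cleavage. The fallback uses known chemistry and sets out from 9. Fluoride-induced reaction of the aryne with commercial (E)-3,4-dimethoxycinnamic acid (CsF, THF, heat) proceeds by carboxylate O-arylation and anionic Fries-type acyl shift to the (E)-2'-hydroxychalcone F1. Oxa-Michael closure, completed if necessary with NaOAc in refluxing EtOH, gives the racemic flavanone F2. Kinetic resolution by asymmetric transfer hydrogenation (RuCl(p-cymene)[(R,R)-TsDPEN], HCO2H/Et3N, EtOAc, rt) should reduce the 2R enantiomer to the (2R,4R)-flavan-4-ol F3 and leave the S ketone, at the cost of half the material. The sequence comes back to the route at 16.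

2. Step 12. The stannane may transfer its allyl group through the γ-carbon and give the branched chain, the 2'',3''-double bond may scramble through the allylpalladium intermediate, or the hindered, doubly ortho-substituted iodide may simply be reduced. The fallback reverses the polarity of the coupling and sets out from 18. Stannylation with Me6Sn2 (Pd(PPh3)4, toluene, 100 °C) gives the arylstannane F4. This is coupled with geranyl bromide 19 itself (Pd2(dba)3, AsPh3, THF, 50 °C), so that the chain enters as a π-allylpalladium bromide and the aryl group is delivered to its primary terminus, again without base. The sequence comes back to the route at 21.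

3. Step 3. Lithiation may occur in part at C6 between the carbamate and the methoxy group and give a regioisomeric silane, or the silyl triflate may attack the MOM acetal. The fallback makes the site of metalation unambiguous and sets out from 1. Double carbamoylation (ClCONEt2, NaH, THF) gives the bis(diethylcarbamate) F5. With s-BuLi/TMEDA at −78 °C this can be lithiated only between the two carbamates, giving the aryllithium F6, and TMSCl then gives the silane F7. LiAlH4 in THF removes both carbamates to the silyl resorcinol F8 (neutral work-up to avoid protodesilylation). Mono-MOM protection as in step 1 gives phenol 8, isolated this time, where the sequence comes back to the route; 8 is triflated to 9 with PhNTf2/DBU as in step 4.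

**Further compounds**
F1 | step 8 | (E)-3-(3,4-dimethoxyphenyl)-1-[2-hydroxy-4-methoxy-6-(methoxymethoxy)phenyl]prop-2-en-1-one | COCOc1cc(OC)cc(O)c1C(=O)/C=C/c1ccc(OC)c(OC)c1
F2 | step 8 | racemic 2-(3,4-dimethoxyphenyl)-7-methoxy-5-(methoxymethoxy)chroman-4-one | COc1ccc(C2CC(=O)c3c(cc(OC)cc3OCOC)O2)cc1OC
F3 | step 8 | (2R,4R)-2-(3,4-dimethoxyphenyl)-7-methoxy-5-(methoxymethoxy)chroman-4-ol | COc1ccc([C@H]2C[C@@H](O)c3c(cc(OC)cc3OCOC)O2)cc1OC
F4 | step 12 | (2S)-2-(3,4-dimethoxyphenyl)-5-hydroxy-7-methoxy-6-(trimethylstannyl)chroman-4-one | COc1ccc([C@@H]2CC(=O)c3c(cc(OC)c([Sn](C)(C)C)c3O)O2)cc1OC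
F5 | step 3 | 5-methoxy-1,3-phenylene bis(diethylcarbamate) | CCN(CC)C(=O)Oc1cc(OC)cc(OC(=O)N(CC)CC)c1
F6 | step 3 | 2-lithio-5-methoxy-1,3-phenylene bis(diethylcarbamate) | [Li]c1c(OC(=O)N(CC)CC)cc(OC)cc1OC(=O)N(CC)CC
F7 | step 3 | 5-methoxy-2-(trimethylsilyl)-1,3-phenylene bis(diethylcarbamate) | CCN(CC)C(=O)Oc1cc(OC)cc(OC(=O)N(CC)CC)c1[Si](C)(C)C
F8 | step 3 | 5-methoxy-2-(trimethylsilyl)benzene-1,3-diol | COc1cc(O)c([Si](C)(C)C)c(O)c1
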